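(The numbers of this flask were chosen freely; the rest is arithmetic.)

Reckon in reciprocal minutes, the one unit in which the fates of every form of the catalyst can be compared.

    free catalyst + left-handed substrate ⇌ catalyst intermediate A (K1 = 64 M⁻¹, k1 = 450 M⁻¹ min⁻¹)
    free catalyst + right-handed substrate ⇌ catalyst intermediate B (K2 = 41 M⁻¹, k2 = 2400 M⁻¹ min⁻¹)
    partner + catalyst intermediate A → free catalyst + left-handed product (k3 = 610 M⁻¹ min⁻¹)
    partner + catalyst intermediate B → free catalyst + right-handed product (k4 = 270 M⁻¹ min⁻¹)
    partner → decomposed reagent (k5 = 0.049 min⁻¹)
    free catalyst + free catalyst ⇌ resting dimer (K6 = 150 M⁻¹, k6 = 67 M⁻¹ min⁻¹)

left-handed substrate 0.020 M; partner 0.0300 M; free catalyst 2.4 mM; right-handed substrate 0.020 M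

- free catalyst is single-handed; left-handed substrate and right-handed substrate are mirror images of each other, charged as a racemate, each of them at the stated concentration
- a step written with two of one species runs at k times the square of its concentration and takes two of it each time
- what is bound to the catalyst counts as converted
- charge of left-handed substrate (flask): 0.020 M

* apparent order in partner when 30% of the left-handed substrate and right-handed substrate together are converted (percent change of the rate of making left-handed product for one percent more partner charged)

Start with partner at 30% conversion. Count one partner per substrate converted, which leaves 0.0180 M. Now climb down the ladder of rates. Intermediate B falls back at 58.5 min⁻¹ and goes on at 4.86 min⁻¹, much slower than it falls back, so treat it as a pre-equilibrium with its substrate. Intermediate A falls back at 7.03 min⁻¹ and goes on at 11.0 min⁻¹, so extra partner still changes its fate. Of intermediate A, 39.0% returns to free catalyst: call this part, fall-back rate over fall-back plus onward rate, the fall-back share w. Lowest on the ladder, drop partner decomposition at 0.049 min⁻¹ and dimer formation at 0.161 min⁻¹ per catalyst, both far slower than the fall-back of intermediate A.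

Take each substrate at what 30% conversion leaves of it. Balancing each intermediate then puts 18.6% of the catalyst in intermediate A and 28.2% in intermediate B. More partner lowers the share in intermediate A and raises free catalyst, by 0.135 percent for one percent more partner. Add that gain to w for a local order of 0.525. Count the same amount of partner gone at fixed conversion, so one percent more charged means 1.67 percent more left. Multiply the two: my reckoning gives 0.876.

The forecast says 0.9, within 0.7 to 1.1, with “a local order of only about 0.5 in partner”.

The simulation gives 1.0, higher than my figure. At 1.30 min, intermediate A falls back at 0.72 of the rate at which it goes on, a fall-back share of 41.9%, larger than the 39.0% reckoned for 30% conversion, which is reached at 1.07 min. At 6.00 min, intermediate A is made at 0.983 of the rate at which it is used up.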